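In a one-step world L + D runs to product until the balance of the smaller charge reads zero, and in this flask, with 1.0 M of L against 1.10 M of D, that limiting reagent is L, so I began by expecting c_L to reach zero.

| flask | L | D | G | remark | time |
|---|---|---|---|---|---|
| south-west | 1 M | 0.55 M (fed, over 2.0 min) | 4.2 mM | run made earlier; the fed solution adds 0.25 times the starting volume |  |
| south-east | 1 M | 0.83 M (fed, over 2.0 min) | 4.2 mM | run made earlier; the fed solution adds 0.25 times the starting volume |  |
| east | 1 M | 1.1 M (fed, over 2.0 min) | 2.1 mM | run made earlier; the fed solution adds 0.25 times the starting volume |  |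
| flask | 1.0 M | 1.10 M (fed, over 2.0 min) | 4.2 mM | the fed solution adds 0.25 times the starting volume | 25 min |

| run | time / min | X / % | J / % |
|---|---|---|---|
| south-west | 6.00 | 4.9 | 40.0 |
| south-west | 12.0 | 2.5 | 47.1 |
| south-west | 20.0 | 1.8 | 48.8 |
| south-west | 25.0 | 1.7 | 49.2 |
| south-west | 30.0 | 2.3 | 49.5 |
| south-east | 6.00 | 7.6 | 54.2 |
| south-east | 12.0 | 4.1 | 65.3 |
| south-east | 20.0 | 2.6 | 69.0 |
| south-east | 25.0 | 3.0 | 69.8 |
| south-east | 30.0 | 2.5 | 69.8 |
| east | 2.50 | 22.0 | 38.2 |
| east | 5.00 | 10.8 | 57.6 |
| east | 8.00 | 7.1 | 68.1 |
| east | 15.0 | 4.1 | 78.1 |
| east | 30.0 | 3.3 | 82.5 |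

(readings scatter by 0.3 percentage points)

- amounts are per litre of the starting volume; all of the dose is in the solution fed
- the reaction counts as stopped when no species that holds the L changes by six tenths of a point or more over the second half of the time

- why nothing more happens at 25 min, or that something still does (it is still moving / no working catalyst is left / forward and back rates have come level / D has run out first / all of L has reacted)
- amount of X at 25 min, in percent of the L charged
- amount of J at 25 min, in percent of the L charged

1. I wrote the balance of L, calling whatever stood in neither X nor J the rest, and I counted one D used for each X or J. But the east run, charged with the flask's L and D, still showed a rest of 14.2 % at 30.0 min beside 0.242 M of unused D, so the one-way picture failed.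

2. I therefore tried mass action on the balance, and from the east run I reckoned 31.2 M⁻¹ for K_b, the balance quotient: c_X + c_J over the product of the rest and c_D, each in the volume after the feed.

3. The objection was that the east run had half the G of the south-east run, so a failing catalyst might have stopped it; yet the south-east run gave 30.5 M⁻¹ at 30.0 min, so I took K_b as a ceiling.

4. The south-west run objected with 42.0 M⁻¹ at 30.0 min, but its D is a small difference of readings, each scattered by 0.3 percentage points, and at 25.0 min it gave 31.6 M⁻¹.

5. With the east run's L and D, the flask shares its ceiling, so I committed to 3.3 % of X and 82.5 % of J. Was it then still? At the flask's G, J rose by 2.1 points and 4.5 points between 12.0 min and 25.0 min in the south-west and south-east runs, against a stopping line of 0.6, so I said still moving.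

The forecast gave it is still moving, 3.4 % of X and 82.6 % of J, on the ground that “equilibrium is not the limit”, where my reckoning used a ceiling and gave 3.3 % of X and 82.5 % of J.

The flask gave 3.34 % of X and 82.1 % of J at 25 min: it is still moving, with a largest change of 5.3 points over the second half of the time.

    L + D ⇌ X (K = 2.74 M⁻¹, k = 4.35 M⁻¹ min⁻¹)
    X + G ⇌ J + G, rate k2*[G]*[X] forward; the back reaction follows from the equilibrium constant (k = 26.4 M⁻¹ min⁻¹)
    G → Q (k = 0.0257 min⁻¹)
    L ⇌ E (K = 1.30, k = 0.293 min⁻¹)
    L + D ⇌ J (K = 71.7 M⁻¹, k = 1.75 M⁻¹ min⁻¹)

The neighbour charged with 2.5 M of L, where D was the smaller charge at 0.440 equiv, held 1.58 % of X and 41.3 % of J with 2.6 % of its D, and its K_b came to 32.3 M⁻¹, the east run's having been 31.2 M⁻¹.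

Readings and results are calculated from invented constants; scatter was added.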